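The earlier runs and the new flask are simulated for substances that don't exist.

The vessel is closed and stirred, so whatever the substrate becomes stays inside it. I wanted to know what target stands there at 1.5 h and which remedy gains most.

| flask | substrate | first nucleophile | second nucleophile | temperature | remark | time |
|---|---|---|---|---|---|---|
| blue | 0.013 M | 0.065 M | 0.0195 M | 80 °C | the very flask that is asked about, followed so far |  |
| amber | 0.013 M | 0.044 M | 0.0195 M | 65 °C | run made earlier |  |
| flask | 0.013 M | 0.0650 M | 0.0195 M | 80 °C |  | 1.5 h |

| run | time / min | target / % | substrate / % |
|---|---|---|---|
| blue | 6.00 | 24 | 0 |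
| blue | 20.0 | 9 | 0 |
| blue | 30.0 | 8 | 2 |
| blue | 50.0 | 7 | 1 |
| blue | 60.0 | 11 | 0 |
| blue | 90.0 | 6 | 0 |
| amber | 0.333 | 8 | 83 |
| amber | 0.500 | 12 | 75 |
| amber | 0.833 | 15 | 64 |
| amber | 1.33 | 16 | 47 |
| amber | 3.00 | 28 | 18 |
| amber | 4.00 | 30 | 8 |

(standard deviation of a reading: 2 percentage points)

- south-east: at 1.5 h add first nucleophile, 50.0% of the amount charged, then wait 3.0 h
- north-east: at 1.5 h raise the temperature by 25 K, then wait 3.0 h
- south: change nothing and wait 3.0 h more
- west: at 1.5 h take out 90% of the target then present, then wait 3.0 h

- what is taken out of target is counted as made
- additions bring no volume worth counting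

1. target, in percent of the substrate first charged, at 1.5 h
2. the remedy with the largest gain of target, or "none" below 2 percentage points (south-east / north-east / south / west / none)
3. target present, with what was taken out counted in, in percent of the substrate first charged, after south-east
4. target present, with what was taken out counted in, in percent of the substrate first charged, after west

In the blue run substrate read 0% at 6.00 min, while target fell from 24% at that time to a flat stretch from 20.0 min on, with a mean reading of 8.20%. Like a first-order system reaching its set point, this looked to me like target resting against a partner form, which is thermodynamic control.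

I needed the pool, meaning target plus whatever it had turned into, and took two ways to it, both as target per substrate used in the amber run. The first reading gave 47.1% and the last gave 32.6%. They parted, and I distrusted the first, since it rests on a reading of 8% with a scatter of 2 percentage points, whereas the last rests on 30%. Amber is colder than blue and holds less first nucleophile, though, so this pool is a carried-over estimate.

Plateau over pool gave 0.251, the resting share: the fraction of the pool standing as target once the flask is quiet. The symmetric case, with target and its partner form equal, is a share of a half, and my reading for blue stood below it.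

If the pool returns to the same share after a removal, the gain is the amount removed times one minus the share. For west that is 5.5 points, a total of 13.7%, whereas a symmetric share would give 3.7 points. Waiting gains nothing on a flat stretch. No run showed the share at another temperature, but with the pool unchanged, warming beats west if it lifts the share past 0.421.

The forecast gave 8%, 8.5% after south-east and 13.5% after west, and chose west, because removal “lets the pool re-equilibrate”. Its pool was about 45%, larger than mine.

The flask gave 8.28%, 8.28% after south-east and 13.9% after west, but the best remedy was north-east, gaining 9.4 points against 5.6 points. At 90.0 min the isomer of the product held 25.7%. Counting target and isomer as one unchanged pool, the north-east target is a resting share of 0.521, past my mark and close to the symmetric half.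

    substrate → intermediate (k = 0.0450 s⁻¹, Ea = 105 kJ mol⁻¹)
    first nucleophile + intermediate → target (k = 15.0 L mol⁻¹ s⁻¹, Ea = 48.0 kJ mol⁻¹)
    second nucleophile + intermediate → other capture product (k = 26.0 L mol⁻¹ s⁻¹, Ea = 57.0 kJ mol⁻¹)
    intermediate → solvolysis product (k = 1.20 s⁻¹, Ea = 82.0 kJ mol⁻¹)
    2 first nucleophile → homo dimer (k = 0.0290 L mol⁻¹ s⁻¹, Ea = 80.0 kJ mol⁻¹)
    target ⇌ isomer of the product (K = 3.10, k = 0.00190 s⁻¹, Ea = 114 kJ mol⁻¹, ΔH = −54.0 kJ mol⁻¹)
    substrate ⇌ dormant form (K = 0.280, k = 0.00150 s⁻¹, Ea = 102 kJ mol⁻¹, ΔH = −51.0 kJ mol⁻¹)
    (constants at 80 °C)

The neighbour with 0.26 M of first nucleophile put 10.8% into other capture product and 26.5% into solvolysis product, leaving a pool of 62.7%. My resting share gives 15.7% of target there, and the computed result is 15.3%.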